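**Retrosynthetic overview**
1. Entonaemin A ⇒ late acylation of the C6-OH of a pyran diol with a silyl-protected orsellinoyl chloride, then global desilylation.
2. 2H-Pyran ring (formed last) ⇒ 6-endo oxa-cyclisation of a 2-(hydroxymethyl)-3-enynyl-cyclohex-2-enone.
3. Enynone ⇒ acetylide 1,2-addition to a 2-(hydroxymethyl)cyclohexenone and oxidative 1,3-transposition; the CH2OH (C1) comes from a Morita–Baylis–Hillman aldol with formaldehyde.
4. Carbocycle (formed first) ⇒ intramolecular aldol/dehydration of an acyclic keto aldehyde made by epoxide opening and Wacker oxidation.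
5. Key C–C bond (C5–C6) ⇒ asymmetric allylboration of methacrolein, which assembles all six ring carbons and sets C6; a matched Sharpless epoxidation then sets C7.

Assumption: (E)-pent-2-en-4-yn-1-ol, orsellinic acid, (+)-Ipc2BOMe and D-(−)-diisopropyl tartrate are bought; atom labels C1, O2, C3, C4, C4a, C5–C8, C8a follow 1H-isochromene numbering of the target.

**Route**

Step 1
Reactants: 1 methacrolein; 2 allylmagnesium bromide
Product: 5 (3R)-2-methylhexa-1,5-dien-3-ol, via B-allyldiisopinocampheylborane 3 (not isolated), via borinate ester 4 (not isolated)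
Conditions: (+)-Ipc2BOMe [from (−)-α-pinene], CH2=CHCH2MgBr, Et2O, 0 °C to rt; then 1, −78 °C; then 3 M NaOH, 30% H2O2, rt
Reagents that add atoms: none
Why: Brown asymmetric allylboration (carbonyl allylation) through a chair Zimmerman–Traxler transition state joins the C3 allyl unit to the C4 enal, forming the C5–C6 bond and setting C6 as R by reagent control (about 90% ee, upgraded in step 2).

Step 2
Reactants: 5 (3R)-2-methylhexa-1,5-dien-3-ol
Product: 6 (1R)-1-[(2S)-2-methyloxiran-2-yl]but-3-en-1-ol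
Conditions: Ti(OiPr)4 (10 mol %), D-(−)-diisopropyl tartrate (15 mol %), t-BuOOH (1.5 equiv), 4 Å MS, CH2Cl2, −20 °C
Reagents that add atoms: tert-butyl hydroperoxide, CC(C)(C)OO
Why: Sharpless asymmetric epoxidation in the matched (fast) pairing gives the erythro epoxy alcohol, setting quaternary C7 relative to C6, while the minor S alcohol reacts slowly and the homoallylic alkene is untouched.

Step 3
Reactants: 6 (1R)-1-[(2S)-2-methyloxiran-2-yl]but-3-en-1-ol
Product: 7 (2S,3R)-1-(benzyloxy)-2-methylhex-5-ene-2,3-diol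
Conditions: BnOH (solvent), NaH (0.3 equiv), 70 °C
Reagents that add atoms: benzyl alcohol, OCc1ccccc1
Why: Base-mediated SN2 epoxide opening by benzyl alkoxide occurs at the unhindered CH2 terminus, so the C–O bond at the tertiary centre is never broken and both stereocentres are retained.

Step 4
Reactants: 7 (2S,3R)-1-(benzyloxy)-2-methylhex-5-ene-2,3-diol
Product: 8 (4S,5R)-4-[(benzyloxy)methyl]-2,2,4-trimethyl-5-(prop-2-en-1-yl)-1,3-dioxolane
Conditions: 2,2-dimethoxypropane, PPTS (cat.), CH2Cl2, rt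
Reagents that add atoms: 2,2-dimethoxypropane, COC(C)(C)OC
Why: Acid-catalysed transketalisation (acetonide formation) ties the secondary and tertiary hydroxyls into a dioxolane that holds the two future carbonyl arms cis and protects the diol through the basic and oxidative steps.

Step 5
Reactants: 8 (4S,5R)-4-[(benzyloxy)methyl]-2,2,4-trimethyl-5-(prop-2-en-1-yl)-1,3-dioxolane
Product: 9 1-{(4R,5S)-5-[(benzyloxy)methyl]-2,2,5-trimethyl-1,3-dioxolan-4-yl}propan-2-one
Conditions: PdCl2 (10 mol %), CuCl (1 equiv), O2 (1 atm), DMF/H2O 7:1, rt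
Reagents that add atoms: water, O (source of the ketone oxygen; dioxygen, O=O, is the terminal oxidant)
Why: Tsuji–Wacker oxidation converts the terminal alkene with Markovnikov selectivity into the methyl ketone, unmasking the allyl group as an acetone enolate equivalent whose CH3 becomes C8a.

Step 6
Reactants: 9 1-{(4R,5S)-5-[(benzyloxy)methyl]-2,2,5-trimethyl-1,3-dioxolan-4-yl}propan-2-one
Product: 10 1-[(4R,5S)-5-(hydroxymethyl)-2,2,5-trimethyl-1,3-dioxolan-4-yl]propan-2-one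
Conditions: H2 (1 atm), 10% Pd/C, EtOAc, rt
Reagents that add atoms: none
Why: Catalytic hydrogenolysis cleaves the benzyl ether cleanly now that no C=C bond remains, leaving ketone and acetonide intact.

Step 7
Reactants: 10 1-[(4R,5S)-5-(hydroxymethyl)-2,2,5-trimethyl-1,3-dioxolan-4-yl]propan-2-one
Product: 11 (4R,5R)-2,2,4-trimethyl-5-(2-oxopropyl)-1,3-dioxolane-4-carbaldehyde
Conditions: Dess–Martin periodinane (1.2 equiv), CH2Cl2, rt
Reagents that add atoms: none
Why: Dess–Martin oxidation gives the non-enolisable α-quaternary aldehyde under neutral conditions without touching the ketone or the acetonide.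

Step 8
Reactants: 11 (4R,5R)-2,2,4-trimethyl-5-(2-oxopropyl)-1,3-dioxolane-4-carbaldehyde
Product: 12 (3aR,7aS)-7-hydroxy-2,2,7a-trimethyl-3a,6,7,7a-tetrahydro-1,3-benzodioxol-5(4H)-one (C7 epimers)
Conditions: LiN(SiMe3)2 (1.1 equiv), THF, −78 °C (inverse addition); sat. NH4Cl at −78 °C
Reagents that add atoms: none
Why: Kinetic deprotonation on the CH3 side of the methyl ketone and intramolecular aldol addition onto the non-enolisable aldehyde closes the carbocycle cis-fused to the dioxolane, the new carbinol centre forming as an inconsequential mixture that is removed in step 9.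

Step 9
Reactants: 12 (3aR,7aS)-7-hydroxy-2,2,7a-trimethyl-3a,6,7,7a-tetrahydro-1,3-benzodioxol-5(4H)-one
Product: 14 (3aR,7aS)-2,2,7a-trimethyl-3a,7a-dihydro-1,3-benzodioxol-5(4H)-one, via mesylate 13 (not isolated)
Conditions: MsCl (1.3 equiv), Et3N (3 equiv), DMAP (cat.), CH2Cl2, 0 °C to rt
Reagents that add atoms: none
Why: Mesylation of the β-hydroxy ketone and E1cB elimination give the conjugated enone, the mesylate being a far better leaving group than the acetonide oxygen at the other β-position.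

Step 10
Reactants: 14 (3aR,7aS)-2,2,7a-trimethyl-3a,7a-dihydro-1,3-benzodioxol-5(4H)-one
Product: 15 (3aR,7aS)-6-(hydroxymethyl)-2,2,7a-trimethyl-3a,7a-dihydro-1,3-benzodioxol-5(4H)-one
Conditions: 37% aq. HCHO (3 equiv), DMAP (0.5 equiv), THF/H2O 1:1, rt
Reagents that add atoms: formaldehyde, C=O
Why: Morita–Baylis–Hillman reaction, an amine-triggered intermolecular aldol addition of the enone α-carbon to formaldehyde, installs the C1 hydroxymethyl group at C8a.

Step 11
Reactants: 15 (3aR,7aS)-6-(hydroxymethyl)-2,2,7a-trimethyl-3a,7a-dihydro-1,3-benzodioxol-5(4H)-one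
Product: 16 (3aR,7aS)-6-({[tert-butyl(dimethyl)silyl]oxy}methyl)-2,2,7a-trimethyl-3a,7a-dihydro-1,3-benzodioxol-5(4H)-one
Conditions: TBSCl (1.2 equiv), imidazole, CH2Cl2, 0 °C to rt
Reagents that add atoms: tert-butyldimethylsilyl chloride, C[Si](C)(Cl)C(C)(C)C
Why: Standard silylation protects the primary allylic alcohol against the acetylide and the chromium oxidant.

Step 12
Reactants: 17 (2E)-pent-2-en-4-yn-1-ol
Product: 18 tert-butyl{[(2E)-pent-2-en-4-yn-1-yl]oxy}diphenylsilane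
Conditions: TBDPSCl (1.1 equiv), imidazole, CH2Cl2, rt
Reagents that add atoms: tert-butyldiphenylsilyl chloride, CC(C)(C)[Si](Cl)(c1ccccc1)c1ccccc1
Why: Silylation with the acid-stable TBDPS group lets this ether survive the later acidic removal of the acetonide and the TBS ether.

Step 13
Reactants: 16 (3aR,7aS)-6-({[tert-butyl(dimethyl)silyl]oxy}methyl)-2,2,7a-trimethyl-3a,7a-dihydro-1,3-benzodioxol-5(4H)-one; 18 tert-butyl{[(2E)-pent-2-en-4-yn-1-yl]oxy}diphenylsilane
Product: 20 (3aR,7aS)-6-({[tert-butyl(dimethyl)silyl]oxy}methyl)-5-[(3E)-5-{[tert-butyl(diphenyl)silyl]oxy}pent-3-en-1-yn-1-yl]-2,2,7a-trimethyl-3a,4,5,7a-tetrahydro-1,3-benzodioxol-5-ol (C5 epimers), via lithium acetylide 19 (not isolated)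
Conditions: 18 (1.3 equiv), n-BuLi (1.25 equiv), THF, −78 °C; then 16, −78 to −40 °C; sat. NH4Cl
Reagents that add atoms: none
Why: The lithium acetylide adds 1,2 to the enone carbonyl faster than it enolises it at −78 °C, attaching the whole enyne side chain to C4a; the new carbinol centre is an epimer mixture erased in step 14.

Step 14
Reactants: 20 tertiary allylic propargylic alcohol
Product: 21 (3aR,7aR)-5-({[tert-butyl(dimethyl)silyl]oxy}methyl)-6-[(3E)-5-{[tert-butyl(diphenyl)silyl]oxy}pent-3-en-1-yn-1-yl]-2,2,3a-trimethyl-7,7a-dihydro-1,3-benzodioxol-4(3aH)-one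
Conditions: pyridinium chlorochromate [C5H5NH][CrO3Cl] (2.5 equiv), NaOAc, 4 Å MS, CH2Cl2, rt
Reagents that add atoms: none
Why: Dauben–Babler oxidative 1,3-transposition moves the oxygen by [3,3] shift of the chromate ester to C8 and oxidises it there, giving the tetrasubstituted enynone with the carbonyl at C8 while C6 and C7 are untouched.

Step 15
Reactants: 21 enynone acetonide
Product: 22 (5R,6R)-3-[(3E)-5-{[tert-butyl(diphenyl)silyl]oxy}pent-3-en-1-yn-1-yl]-5,6-dihydroxy-2-(hydroxymethyl)-6-methylcyclohex-2-en-1-one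
Conditions: TFA/H2O/CH2Cl2 9:1:10, 0 °C
Reagents that add atoms: none
Why: Aqueous acid hydrolyses the acetonide and the primary TBS ether while the far more acid-stable primary TBDPS ether is kept.

Step 16
Reactants: 22 triol enynone
Product: 23 (6R,7R)-3-[(1E)-3-{[tert-butyl(diphenyl)silyl]oxy}prop-1-en-1-yl]-6,7-dihydroxy-7-methyl-6,7-dihydro-1H-isochromen-8(5H)-one
Conditions: AgOTf (AgOSO2CF3, 5 mol %), CH2Cl2, rt
Reagents that add atoms: none
Why: Silver-catalysed 6-endo-dig hydroalkoxylation (an oxa-1,6-conjugate addition of the CH2OH to the ynenone) forms the 2H-pyran because C3 is the electrophilic δ-terminus, whereas the 5-exo mode lacks this activation and the C6 hydroxyl cannot reach the alkyne.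

Step 17
Reactants: 24 orsellinic acid (2,4-dihydroxy-6-methylbenzoic acid)
Product: 25 tert-butyl(dimethyl)silyl 2,4-bis{[tert-butyl(dimethyl)silyl]oxy}-6-methylbenzoate
Conditions: TBSCl (3.3 equiv), imidazole (6 equiv), DMF, rt
Reagents that add atoms: tert-butyldimethylsilyl chloride, C[Si](C)(Cl)C(C)(C)C
Why: Exhaustive silylation masks both phenols and turns the acid into a silyl ester ready for direct chloride formation.

Step 18
Reactants: 25 tris-silylated orsellinic acid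
Product: 26 2,4-bis{[tert-butyl(dimethyl)silyl]oxy}-6-methylbenzoyl chloride
Conditions: (COCl)2 (1.2 equiv), DMF (cat.), CH2Cl2, 0 °C to rt; concentrate and use crude
Reagents that add atoms: oxalyl chloride, O=C(Cl)C(Cl)=O
Why: Vilsmeier-type activation exchanges the silyl ester for the acid chloride under neutral conditions that leave the aryl silyl ethers intact.

Step 19
Reactants: 23 pyran diol; 26 2,4-bis{[tert-butyl(dimethyl)silyl]oxy}-6-methylbenzoyl chloride
Product: 27 (6R,7R)-3-[(1E)-3-{[tert-butyl(diphenyl)silyl]oxy}prop-1-en-1-yl]-7-hydroxy-7-methyl-8-oxo-5,6,7,8-tetrahydro-1H-isochromen-6-yl 2,4-bis{[tert-butyl(dimethyl)silyl]oxy}-6-methylbenzoate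
Conditions: 26 (1.5 equiv), DMAP (2 equiv), Et3N (3 equiv), CH2Cl2, 0 °C to rt
Reagents that add atoms: none
Why: DMAP-catalysed acylation (nucleophilic acyl substitution) takes place at the secondary C6 hydroxyl because the tertiary α-ketol hydroxyl at C7 is far more hindered, with retention at C6 since its C–O bond is not broken.

Step 20
Reactants: 27 silyl-protected ester
Product: 28 entonaemin A
Conditions: Bu4NF (4 equiv), AcOH (4 equiv), THF, 0 °C to rt
Reagents that add atoms: none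
Why: Acetic acid-buffered fluoride desilylation removes the two aryl TBS ethers and the primary TBDPS ether under near-neutral conditions that avoid acyl migration or β-elimination of the ester.

**Compound list**

1 | methacrolein (2-methylprop-2-enal) | CC(=C)C=O | starting material
2 | allylmagnesium bromide | C=CC[Mg]Br | starting material
3 | allylbis[(1S,2R,3S,5S)-2,6,6-trimethylbicyclo[3.1.1]heptan-3-yl]borane (B-allyldiisopinocampheylborane, formed in the flask) | C=CCB([C@H]1C[C@H]2C[C@@H]([C@@H]1C)C2(C)C)[C@H]1C[C@H]2C[C@@H]([C@@H]1C)C2(C)C | intermediate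
4 | (3R)-2-methylhexa-1,5-dien-3-yl bis[(1S,2R,3S,5S)-2,6,6-trimethylbicyclo[3.1.1]heptan-3-yl]borinate (formed in the flask) | C=CC[C@@H](OB([C@H]1C[C@H]2C[C@@H]([C@@H]1C)C2(C)C)[C@H]1C[C@H]2C[C@@H]([C@@H]1C)C2(C)C)C(C)=C | intermediate
5 | (3R)-2-methylhexa-1,5-dien-3-ol | C=CC[C@@H](O)C(C)=C | intermediate
6 | (1R)-1-[(2S)-2-methyloxiran-2-yl]but-3-en-1-ol | C=CC[C@@H](O)[C@]1(C)CO1 | intermediate
7 | (2S,3R)-1-(benzyloxy)-2-methylhex-5-ene-2,3-diol | C=CC[C@@H](O)[C@@](C)(O)COCc1ccccc1 | intermediate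
8 | (4S,5R)-4-[(benzyloxy)methyl]-2,2,4-trimethyl-5-(prop-2-en-1-yl)-1,3-dioxolane | C=CC[C@H]1OC(C)(C)O[C@@]1(C)COCc1ccccc1 | intermediate
9 | 1-{(4R,5S)-5-[(benzyloxy)methyl]-2,2,5-trimethyl-1,3-dioxolan-4-yl}propan-2-one | CC(=O)C[C@H]1OC(C)(C)O[C@@]1(C)COCc1ccccc1 | intermediate
10 | 1-[(4R,5S)-5-(hydroxymethyl)-2,2,5-trimethyl-1,3-dioxolan-4-yl]propan-2-one | CC(=O)C[C@H]1OC(C)(C)O[C@@]1(C)CO | intermediate
11 | (4R,5R)-2,2,4-trimethyl-5-(2-oxopropyl)-1,3-dioxolane-4-carbaldehyde | CC(=O)C[C@H]1OC(C)(C)O[C@@]1(C)C=O | intermediate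
12 | (3aR,7aS)-7-hydroxy-2,2,7a-trimethyl-3a,6,7,7a-tetrahydro-1,3-benzodioxol-5(4H)-one (C7 epimers) | CC1(C)O[C@@H]2CC(=O)CC(O)[C@]2(C)O1 | intermediate
13 | (3aR,7aR)-2,2,7a-trimethyl-5-oxohexahydro-1,3-benzodioxol-7-yl methanesulfonate (C7 epimers, formed in the flask) | CC1(C)O[C@@H]2CC(=O)CC(OS(C)(=O)=O)[C@]2(C)O1 | intermediate
14 | (3aR,7aS)-2,2,7a-trimethyl-3a,7a-dihydro-1,3-benzodioxol-5(4H)-one | CC1(C)O[C@@H]2CC(=O)C=C[C@]2(C)O1 | intermediate
15 | (3aR,7aS)-6-(hydroxymethyl)-2,2,7a-trimethyl-3a,7a-dihydro-1,3-benzodioxol-5(4H)-one | CC1(C)O[C@@H]2CC(=O)C(CO)=C[C@]2(C)O1 | intermediate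
16 | (3aR,7aS)-6-({[tert-butyl(dimethyl)silyl]oxy}methyl)-2,2,7a-trimethyl-3a,7a-dihydro-1,3-benzodioxol-5(4H)-one | CC1(C)O[C@@H]2CC(=O)C(CO[Si](C)(C)C(C)(C)C)=C[C@]2(C)O1 | intermediate
17 | (2E)-pent-2-en-4-yn-1-ol | C#C/C=C/CO | starting material
18 | tert-butyl{[(2E)-pent-2-en-4-yn-1-yl]oxy}diphenylsilane | C#C/C=C/CO[Si](c1ccccc1)(c1ccccc1)C(C)(C)C | intermediate
19 | lithium (3E)-5-{[tert-butyl(diphenyl)silyl]oxy}pent-3-en-1-yn-1-ide (formed in the flask) | [Li]C#C/C=C/CO[Si](c1ccccc1)(c1ccccc1)C(C)(C)C | intermediate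
20 | (3aR,7aS)-6-({[tert-butyl(dimethyl)silyl]oxy}methyl)-5-[(3E)-5-{[tert-butyl(diphenyl)silyl]oxy}pent-3-en-1-yn-1-yl]-2,2,7a-trimethyl-3a,4,5,7a-tetrahydro-1,3-benzodioxol-5-ol (C5 epimers) | CC1(C)O[C@@H]2CC(O)(C#C/C=C/CO[Si](c3ccccc3)(c3ccccc3)C(C)(C)C)C(CO[Si](C)(C)C(C)(C)C)=C[C@]2(C)O1 | intermediate
21 | (3aR,7aR)-5-({[tert-butyl(dimethyl)silyl]oxy}methyl)-6-[(3E)-5-{[tert-butyl(diphenyl)silyl]oxy}pent-3-en-1-yn-1-yl]-2,2,3a-trimethyl-7,7a-dihydro-1,3-benzodioxol-4(3aH)-one | CC1(C)O[C@@H]2CC(C#C/C=C/CO[Si](c3ccccc3)(c3ccccc3)C(C)(C)C)=C(CO[Si](C)(C)C(C)(C)C)C(=O)[C@]2(C)O1 | intermediate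
22 | (5R,6R)-3-[(3E)-5-{[tert-butyl(diphenyl)silyl]oxy}pent-3-en-1-yn-1-yl]-5,6-dihydroxy-2-(hydroxymethyl)-6-methylcyclohex-2-en-1-one | O[C@@H]1CC(C#C/C=C/CO[Si](c2ccccc2)(c2ccccc2)C(C)(C)C)=C(CO)C(=O)[C@]1(C)O | intermediate
23 | (6R,7R)-3-[(1E)-3-{[tert-butyl(diphenyl)silyl]oxy}prop-1-en-1-yl]-6,7-dihydroxy-7-methyl-6,7-dihydro-1H-isochromen-8(5H)-one | O[C@@H]1CC2=C(COC(/C=C/CO[Si](c3ccccc3)(c3ccccc3)C(C)(C)C)=C2)C(=O)[C@]1(C)O | intermediate
24 | orsellinic acid (2,4-dihydroxy-6-methylbenzoic acid) | Cc1cc(O)cc(O)c1C(=O)O | starting material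
25 | tert-butyl(dimethyl)silyl 2,4-bis{[tert-butyl(dimethyl)silyl]oxy}-6-methylbenzoate | Cc1cc(O[Si](C)(C)C(C)(C)C)cc(O[Si](C)(C)C(C)(C)C)c1C(=O)O[Si](C)(C)C(C)(C)C | intermediate
26 | 2,4-bis{[tert-butyl(dimethyl)silyl]oxy}-6-methylbenzoyl chloride | Cc1cc(O[Si](C)(C)C(C)(C)C)cc(O[Si](C)(C)C(C)(C)C)c1C(Cl)=O | intermediate
27 | (6R,7R)-3-[(1E)-3-{[tert-butyl(diphenyl)silyl]oxy}prop-1-en-1-yl]-7-hydroxy-7-methyl-8-oxo-5,6,7,8-tetrahydro-1H-isochromen-6-yl 2,4-bis{[tert-butyl(dimethyl)silyl]oxy}-6-methylbenzoate | Cc1cc(O[Si](C)(C)C(C)(C)C)cc(O[Si](C)(C)C(C)(C)C)c1C(=O)O[C@@H]1CC2=C(COC(/C=C/CO[Si](c3ccccc3)(c3ccccc3)C(C)(C)C)=C2)C(=O)[C@]1(C)O | intermediate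
28 | entonaemin A, (6R,7R)-7-hydroxy-3-[(1E)-3-hydroxyprop-1-en-1-yl]-7-methyl-8-oxo-5,6,7,8-tetrahydro-1H-isochromen-6-yl 2,4-dihydroxy-6-methylbenzoate | Cc1cc(O)cc(O)c1C(=O)O[C@@H]1CC2=C(COC(/C=C/CO)=C2)C(=O)[C@]1(C)O | target

**Totals**
Total step count: 20.
Longest linear sequence: 17 steps (steps 1–11, 13–16, 19, 20). Step 12 and steps 17–18 are side branches.

**Three steps most likely to fail, each with a fallback**

Step 10 (Morita–Baylis–Hillman on a hindered, base-sensitive enone; slow reaction or β-elimination of the acetonide oxygen are the risks). The fallback sets out from 14. α-Iodination (I2, pyridine, CH2Cl2, rt) gives (3aR,7aS)-6-iodo-2,2,7a-trimethyl-3a,7a-dihydro-1,3-benzodioxol-5(4H)-one F1. Stille coupling of F1 with (tributylstannyl)methanol (Pd(PPh3)4, zerovalent palladium, dioxane, 80 °C) then gives 15, where the route is rejoined.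

Step 14 (oxidative transposition to an allylic terminus next to the quaternary C7; dehydration or incomplete migration are the risks). The fallback sets out from 20. Ph3SiOReO3 (heptavalent rhenium, 3 mol %, Et2O, 0 °C) catalyses the 1,3-hydroxyl shift to the thermodynamically favoured conjugated alcohol (3aS,7aR)-5-({[tert-butyl(dimethyl)silyl]oxy}methyl)-6-[(3E)-5-{[tert-butyl(diphenyl)silyl]oxy}pent-3-en-1-yn-1-yl]-2,2,3a-trimethyl-3a,4,7,7a-tetrahydro-1,3-benzodioxol-4-ol F2 (C4 epimers). Dess–Martin oxidation of F2 gives 21, where the route is rejoined.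

Step 19 (acylation of a hindered secondary alcohol with a 2,6-disubstituted benzoyl chloride). The fallback sets out from 23 and 24 and changes the acyl donor to a benzodioxinone that is opened by the alkoxide. Orsellinic acid 24 with acetone, trifluoroacetic anhydride and TFA gives 7-hydroxy-2,2,5-trimethyl-4H-1,3-benzodioxin-4-one F3. Silylation (TBSCl, imidazole) gives 7-{[tert-butyl(dimethyl)silyl]oxy}-2,2,5-trimethyl-4H-1,3-benzodioxin-4-one F4. The sodium alkoxide of 23 (NaN(SiMe3)2, 1.1 equiv, THF, 0 °C; NH4Cl quench) opens F4 with loss of acetone, the acyl group settling on the less hindered secondary oxygen, to give (6R,7R)-3-[(1E)-3-{[tert-butyl(diphenyl)silyl]oxy}prop-1-en-1-yl]-7-hydroxy-7-methyl-8-oxo-5,6,7,8-tetrahydro-1H-isochromen-6-yl 4-{[tert-butyl(dimethyl)silyl]oxy}-2-hydroxy-6-methylbenzoate F5. Desilylation of F5 with Bu4NF/AcOH, as in step 20, gives 28.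

**Further compounds**

F1 | step 10 | (3aR,7aS)-6-iodo-2,2,7a-trimethyl-3a,7a-dihydro-1,3-benzodioxol-5(4H)-one | CC1(C)O[C@@H]2CC(=O)C(I)=C[C@]2(C)O1
F2 | step 14 | (3aS,7aR)-5-({[tert-butyl(dimethyl)silyl]oxy}methyl)-6-[(3E)-5-{[tert-butyl(diphenyl)silyl]oxy}pent-3-en-1-yn-1-yl]-2,2,3a-trimethyl-3a,4,7,7a-tetrahydro-1,3-benzodioxol-4-ol (C4 epimers) | CC1(C)O[C@@H]2CC(C#C/C=C/CO[Si](c3ccccc3)(c3ccccc3)C(C)(C)C)=C(CO[Si](C)(C)C(C)(C)C)C(O)[C@]2(C)O1
F3 | step 19 | 7-hydroxy-2,2,5-trimethyl-4H-1,3-benzodioxin-4-one | Cc1cc(O)cc2OC(C)(C)OC(=O)c12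
F4 | step 19 | 7-{[tert-butyl(dimethyl)silyl]oxy}-2,2,5-trimethyl-4H-1,3-benzodioxin-4-one | Cc1cc(O[Si](C)(C)C(C)(C)C)cc2OC(C)(C)OC(=O)c12
F5 | step 19 | (6R,7R)-3-[(1E)-3-{[tert-butyl(diphenyl)silyl]oxy}prop-1-en-1-yl]-7-hydroxy-7-methyl-8-oxo-5,6,7,8-tetrahydro-1H-isochromen-6-yl 4-{[tert-butyl(dimethyl)silyl]oxy}-2-hydroxy-6-methylbenzoate | Cc1cc(O[Si](C)(C)C(C)(C)C)cc(O)c1C(=O)O[C@@H]1CC2=C(COC(/C=C/CO[Si](c3ccccc3)(c3ccccc3)C(C)(C)C)=C2)C(=O)[C@]1(C)O
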